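I have no constants for these flasks, but from Tuesday's run I can read a ratio of them and a rate constant, and I carry both.

| setting | Tuesday's | Sunday's | teal | violet | red |
|---|---|---|---|---|---|
| substrate | 0.025 M | 0.038 M | 0.025 M (fed, over 6.0 h) | 0.025 M | 0.025 M |
| partner | 0.0625 M | 0.0625 M | 0.0625 M | 0.0625 M (fed, over 6.0 h) | 0.0625 M |
| remark | run made earlier | run made earlier | all else is in the flask from the start; the feed brings no volume worth counting | all else is in the flask from the start; the feed brings no volume worth counting | everything together at the start |
| time |  |  | 8.0 h | 8.0 h | 8.0 h |

| run | time / h | homo dimer / % | first product / % |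
|---|---|---|---|
| Tuesday's | 1.00 | 27.7 | 5.7 |
| Tuesday's | 3.00 | 48.7 | 9.4 |
| Tuesday's | 5.00 | 54.5 | 11.7 |
| Tuesday's | 8.00 | 58.4 | 10.8 |
| Sunday's | 0.333 | 17.6 | 1.8 |
| Sunday's | 0.833 | 33.3 | 3.8 |
| Sunday's | 1.50 | 46.0 | 6.4 |
| Sunday's | 2.50 | 54.2 | 7.9 |

(readings scatter by 0.5 percentage points)

- percent here means substrate units held: one homo dimer counts as two
- reactions considered so far: substrate + partner -> first product + by-product; 2 substrate -> homo dimer; partner + other mono adduct -> double product + by-product; partner + first product -> double product + by-product; substrate + partner -> other mono adduct + by-product; substrate + by-product -> side product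

1. which flask leads in amount of homo dimer, in percent of the substrate charged ("all alike" within 1.5 percentage points) (teal / violet / red / all alike)
2. how much homo dimer is there at the end, in percent of the substrate charged: teal
3. how much homo dimer is there at the end, in percent of the substrate charged: violet
4. how much homo dimer is there at the end, in percent of the substrate charged: red

Let s be the substrate as a fraction of its charge, and b the partner as a fraction of its own. Homo dimer takes substrate as s squared, and the adduct family (first product, other mono adduct, double product) takes it as s times b. So at this substrate charge the homo dimer gained per adduct gained, a selectivity factor, is s over b divided by a constant. In Tuesday's first hour s falls from the whole charge to about 66.6%, with mean 0.833. Homo dimer gains 27.7% against 5.7% of first product, so, with b taken as full and first product standing for the family, that divisor reads 0.171. This crossover fraction, the s at which the two routes gain alike at full partner, grows in step with the partner charge. The same hour reads the homo dimer rate constant as 0.416 h⁻¹.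

Now teal in slow motion. In the first instants s is near zero and the feed adds 0.167 h⁻¹, so adducts lead until s passes the crossover, after about 1.03 h. In the middle homo dimer leads, and s climbs towards the level where feed equals consumption, 0.553. After the feed stops, s falls and the ratio falls with it. Weighted by turnover, a ramp averages 0.667 of its top, which is 0.369. So I expect teal to end near 2.15 homo dimer per adduct, less than Tuesday's opening 4.86. In violet, b averages 0.250 over the first 3.00 h, less than the full charge, so homo dimer gains more per adduct there. Red repeats Tuesday, which read 58.4%. My order is violet, red, teal.

The forecast names violet, with 45% for teal, 70% for violet and 59% for red: “slow substrate feed keeps s low, favouring the adducts”.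

The simulation gives violet in the lead, with teal 45.0%, violet 70.5% and red 59.1%.

    substrate + partner → first product + by-product (k = 0.0180 L mol⁻¹ min⁻¹)
    2 substrate → homo dimer (k = 0.140 L mol⁻¹ min⁻¹)
    partner + other mono adduct → double product + by-product (k = 0.00910 L mol⁻¹ min⁻¹)
    partner + first product → double product + by-product (k = 0.0270 L mol⁻¹ min⁻¹)
    substrate + partner → other mono adduct + by-product (k = 0.00160 L mol⁻¹ min⁻¹)
    substrate + by-product → side product (k = 0.190 L mol⁻¹ min⁻¹)

Teal held 43.7% substrate at 4.00 h and 49.2% at 6.00 h, while homo dimer went from 14.3% to 32.8%. At 8.00 h teal stands at 12.9% first product, 1.41% other mono adduct and 4.88% double product, which makes 2.34 homo dimer per adduct against my 2.15.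

The neighbour flask is teal with 0.11 M of partner. Its crossover becomes 0.302, its top 0.500, and its expected ratio 1.10. It gives 36.0% homo dimer and a ratio of 1.19.

The readings were generated by integration for substances that don't exist; scatter was added.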